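**Strategy.** The pyran ring of the flavan is closed at its C3–C4 edge. C4 is the benzylic carbon on phloroglucinol ring A and C3 the methylene next to the aryl-bearing C2–O1 stereocentre, so C3=C4 is the retron of a 2H-chromene made by ring-closing metathesis. In one operation the key step closes the ring by this bond without touching C2. Its precursor is an ortho-vinylphenyl (R)-1-arylallyl ether, whose C2–O bond and configuration come from an iridium-catalysed allylic etherification. The flavan is then brominated and borylated at C8 and joined to 3-iodo-apigenin tribenzyl ether by an atroposelective Suzuki coupling. After hydrogenolysis the 7-OH adds to flavone C2, the axis dictating the cis-fused ketal.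

Key step: step 5

Remark: the C3–C8″ biaryl axis of 18 and 19 is assumed to be configurationally stable at room temperature (four ortho substituents); SMILES cannot show it, so the descriptor (aS) stands in the names only.

Step 1
Reactants: 1 3,5-bis(benzyloxy)phenol
Product: 2 2,4-bis(benzyloxy)-6-hydroxybenzaldehyde
Conditions: MgCl2 (2 equiv), Et3N (4 equiv), (CH2O)n (6 equiv), MeCN, reflux
Reagents that add atoms: paraformaldehyde (as formaldehyde), C=O
Why: Magnesium-mediated ortho-formylation of a phenol: the magnesium phenoxide delivers formaldehyde to an ortho carbon (both are equivalent in 1) and a second formaldehyde oxidises the benzylic alkoxide to the aldehyde, which becomes C4 of the flavan.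

Step 2
Reactants: 2 2,4-bis(benzyloxy)-6-hydroxybenzaldehyde
Product: 3 3,5-bis(benzyloxy)-2-vinylphenol
Conditions: Ph3PCH3Br (3 equiv), KOtBu (3 equiv), THF, 0 °C to rt
Reagents that add atoms: methyltriphenylphosphonium bromide, C[P+](c1ccccc1)(c1ccccc1)c1ccccc1.[Br-]
Why: Wittig methylenation, in which excess ylide tolerates the free phenol (deprotonated first) and should give the ortho-vinylphenol.

Step 3
Reactants: 4 1-(benzyloxy)-4-vinylbenzene; 5 allyl methyl carbonate (4 equiv)
Product: 6 (E)-3-[4-(benzyloxy)phenyl]prop-2-en-1-yl methyl carbonate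
Conditions: second-generation Grubbs catalyst (2 mol%), CH2Cl2, 40 °C
Reagents that add atoms: none
Why: Olefin cross-metathesis of a styrene with an excess of an allylic carbonate, which under thermodynamic control should give the E-cinnamyl carbonate.

Step 4
Reactants: 3 3,5-bis(benzyloxy)-2-vinylphenol; 6 (E)-3-[4-(benzyloxy)phenyl]prop-2-en-1-yl methyl carbonate
Product: 8 (R)-1,5-bis(benzyloxy)-3-{[1-(4-benzyloxyphenyl)allyl]oxy}-2-vinylbenzene, via lithium phenoxide 7 (not isolated)
Conditions: n-BuLi (1.0 equiv), THF, 0 °C; then 6, [Ir(cod)Cl]2 (2 mol%), (Ra,R,R)-O,O′-(1,1′-binaphthyl-2,2′-diyl) N,N-bis(1-phenylethyl)phosphoramidite (4 mol%; antipode chosen to give the R ether), THF, rt to 40 °C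
Reagents that add atoms: none
Why: Iridium-catalysed asymmetric allylic etherification: the phenoxide oxygen attacks the aryl-substituted terminus of the cyclometalated iridium–phosphoramidite allyl complex, giving the branched ether and setting the future flavan C2 (R) by catalyst control.

Step 5
Reactants: 8 (R)-1,5-bis(benzyloxy)-3-{[1-(4-benzyloxyphenyl)allyl]oxy}-2-vinylbenzene
Product: 9 (2R)-5,7-bis(benzyloxy)-2-(4-benzyloxyphenyl)-2H-chromene
Conditions: second-generation Grubbs catalyst (5 mol%), 1,4-benzoquinone (10 mol%), CH2Cl2 (0.01 M), 40 °C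
Reagents that add atoms: none
Why: Ring-closing olefin metathesis: the ruthenium alkylidene loads on the unhindered allyl-ether vinyl group, undergoes intramolecular [2+2] cycloaddition and cycloreversion with the ortho-styrenyl olefin and expels ethene, forming the C3=C4 bond. The closest known reaction is the metathesis of 2-vinylphenyl allyl ethers to 2H-chromenes. The six-membered pyran ring is closed by this single C=C bond, both olefinic carbons ending inside the ring with the cis geometry the ring imposes. No stereocentre is created; C2 (R) from step 4 is carried through because neither its C–O nor its C–H bond takes part. The step needs cyclisation over oligomerisation and no olefin migration (a shift of the double bond to C2 would erase the centre); the ortho placement of both olefins on the arene plus high dilution should secure the first, and benzoquinone as ruthenium hydride scavenger the second.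

Step 6
Reactants: 9 (2R)-5,7-bis(benzyloxy)-2-(4-benzyloxyphenyl)-2H-chromene
Product: 10 (2R)-5,7-bis(benzyloxy)-2-(4-benzyloxyphenyl)chroman
Conditions: 2-nitrobenzenesulfonohydrazide (6 equiv), Et3N, CH2Cl2, rt
Reagents that add atoms: none
Why: Diimide reduction (concerted syn hydrogen transfer from HN=NH) saturates the cis C3=C4 bond without a metal hydride, so no double-bond migration can scramble C2, and the benzyl ethers and the benzylic C2–O1 bond are left intact.

Step 7
Reactants: 10 (2R)-5,7-bis(benzyloxy)-2-(4-benzyloxyphenyl)chroman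
Product: 11 (2R)-8-bromo-5,7-bis(benzyloxy)-2-(4-benzyloxyphenyl)chroman
Conditions: NBS (1.0 equiv), CH2Cl2, −78 to 0 °C, dark
Reagents that add atoms: N-bromosuccinimide, O=C1CCC(=O)N1Br
Why: Electrophilic aromatic bromination of ring A, expected at C8 (between the ring oxygen and one benzyloxy group) and not at the more hindered C6 (between two benzyloxy groups), as is known for 5,7-di-O-benzylflavans.

Step 8
Reactants: 11 (2R)-8-bromo-5,7-bis(benzyloxy)-2-(4-benzyloxyphenyl)chroman
Product: 13 (2R)-5,7-bis(benzyloxy)-2-(4-benzyloxyphenyl)-8-(4,4,5,5-tetramethyl-1,3,2-dioxaborolan-2-yl)chroman, via aryllithium 12 (not isolated)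
Conditions: n-BuLi (1.1 equiv), THF, −78 °C; then 2-isopropoxy-4,4,5,5-tetramethyl-1,3,2-dioxaborolane, −78 °C to rt
Reagents that add atoms: 2-isopropoxy-4,4,5,5-tetramethyl-1,3,2-dioxaborolane, CC(C)OB1OC(C)(C)C(C)(C)O1
Why: Bromine–lithium exchange at low temperature followed by borylation of the aryllithium with the isopropoxy pinacol borate.

Step 9
Reactants: 14 apigenin
Product: 15 5,7-bis(benzyloxy)-2-(4-benzyloxyphenyl)-4H-chromen-4-one
Conditions: BnBr (4 equiv), K2CO3 (5 equiv), DMF, 80 °C
Reagents that add atoms: benzyl bromide, BrCc1ccccc1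
Why: Williamson etherification under forcing conditions, which should also alkylate the hydrogen-bonded 5-OH.

Step 10
Reactants: 15 5,7-bis(benzyloxy)-2-(4-benzyloxyphenyl)-4H-chromen-4-one
Product: 17 5,7-bis(benzyloxy)-2-(4-benzyloxyphenyl)-3-iodo-4H-chromen-4-one, via 3-lithioflavone 16 (not isolated)
Conditions: LiN(iPr)2 (1.3 equiv), THF, −78 °C; then I2 (1.5 equiv)
Reagents that add atoms: iodine, II
Why: Directed lithiation of the flavone at C3 (its only vinylic C–H, next to the carbonyl) and iodine quench place the halogen regiospecifically, avoiding electrophilic iodination of the electron-rich rings.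

Step 11
Reactants: 13 (2R)-5,7-bis(benzyloxy)-2-(4-benzyloxyphenyl)-8-(pinacolboryl)chroman; 17 5,7-bis(benzyloxy)-2-(4-benzyloxyphenyl)-3-iodo-4H-chromen-4-one
Product: 18 (aS)-3-[(2R)-5,7-bis(benzyloxy)-2-(4-benzyloxyphenyl)chroman-8-yl]-5,7-bis(benzyloxy)-2-(4-benzyloxyphenyl)-4H-chromen-4-one
Conditions: Pd(OAc)2 (5 mol%), BI-DIME (P-chiral monophosphine, 10 mol%; antipode selected for the aS axis), K3PO4 (3 equiv), toluene/H2O, 50 °C; chromatography of the atropisomers
Reagents that add atoms: none
Why: Suzuki–Miyaura coupling forming a tetra-ortho-substituted aryl–chromone bond, in which the chiral ligand sets the sense of the new axis (atroposelective coupling); the two atropisomers are diastereomers through flavan C2 and separable, and (aS) is the one whose 7″-oxygen lies over the C2 face that leads to the (S)-ketal.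

Step 12
Reactants: 18 (aS)-hexabenzyl 3-(flavan-8-yl)flavone
Product: 20 target CNP0179743.1 (cis-fused benzofuro[2,3-b]chromen-11-one ketal; ketal carbon S; ring-fusion CH S; flavan C2 R), via hexaphenol flavone 19 (not isolated)
Conditions: H2 (1 atm), Pd(OH)2/C, THF/MeOH, rt; filter under argon; then (PhO)2P(O)OH (20 mol%), THF, 0 °C to rt, stopped at maximum ketal
Reagents that add atoms: none
Why: Proposed new method: after hydrogenolysis of the six benzyl ethers, the acid activates the chromone carbonyl (4-hydroxyflavylium character at C2) and the 7″-OH, held over one face of C2 by the axis, adds 5-exo to the C2=O1 oxocarbenium, so the axial chirality is transferred to the ketal carbon (S); tautomerisation of the enol then puts H on C3 in the only strain-free, cis-fused sense (S), and the resulting ketone should persist because its reopening requires enolisation. The closest known reactions are the acid-mediated closure of a phenol onto C2 of flavylium or flav-2-ene units (A-type proanthocyanidin ketals) and the 2′-hydroxychalcone to flavanone oxa-Michael addition.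

**Compound list**

1 | 3,5-bis(benzyloxy)phenol | Oc1cc(OCc2ccccc2)cc(OCc2ccccc2)c1 | starting material
2 | 2,4-bis(benzyloxy)-6-hydroxybenzaldehyde | O=Cc1c(O)cc(OCc2ccccc2)cc1OCc1ccccc1 | intermediate
3 | 3,5-bis(benzyloxy)-2-vinylphenol | C=Cc1c(O)cc(OCc2ccccc2)cc1OCc1ccccc1 | intermediate
4 | 1-(benzyloxy)-4-vinylbenzene | C=Cc1ccc(OCc2ccccc2)cc1 | starting material
5 | allyl methyl carbonate | C=CCOC(=O)OC | starting material
6 | (E)-3-[4-(benzyloxy)phenyl]prop-2-en-1-yl methyl carbonate | COC(=O)OC/C=C/c1ccc(OCc2ccccc2)cc1 | intermediate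
7 | lithium 3,5-bis(benzyloxy)-2-vinylphenoxide | [Li+].[O-]c1cc(OCc2ccccc2)cc(OCc2ccccc2)c1C=C | intermediate
8 | (R)-1,5-bis(benzyloxy)-3-{[1-(4-benzyloxyphenyl)allyl]oxy}-2-vinylbenzene | C=Cc1c(OCc2ccccc2)cc(OCc2ccccc2)cc1O[C@@H](c1ccc(OCc2ccccc2)cc1)C=C | intermediate
9 | (2R)-5,7-bis(benzyloxy)-2-(4-benzyloxyphenyl)-2H-chromene | c1(OCc2ccccc2)cc(OCc2ccccc2)c2c(c1)O[C@@H](c1ccc(OCc3ccccc3)cc1)C=C2 | intermediate
10 | (2R)-5,7-bis(benzyloxy)-2-(4-benzyloxyphenyl)chroman | c1(OCc2ccccc2)cc(OCc2ccccc2)c2c(c1)O[C@@H](c1ccc(OCc3ccccc3)cc1)CC2 | intermediate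
11 | (2R)-8-bromo-5,7-bis(benzyloxy)-2-(4-benzyloxyphenyl)chroman | c1(OCc2ccccc2)cc(OCc2ccccc2)c2c(c1Br)O[C@@H](c1ccc(OCc3ccccc3)cc1)CC2 | intermediate
12 | (2R)-5,7-bis(benzyloxy)-2-(4-benzyloxyphenyl)chroman-8-yllithium | c1(OCc2ccccc2)cc(OCc2ccccc2)c2c(c1[Li])O[C@@H](c1ccc(OCc3ccccc3)cc1)CC2 | intermediate
13 | (2R)-5,7-bis(benzyloxy)-2-(4-benzyloxyphenyl)-8-(4,4,5,5-tetramethyl-1,3,2-dioxaborolan-2-yl)chroman | c1(OCc2ccccc2)cc(OCc2ccccc2)c2c(c1B1OC(C)(C)C(C)(C)O1)O[C@@H](c1ccc(OCc3ccccc3)cc1)CC2 | intermediate
14 | apigenin (5,7-dihydroxy-2-(4-hydroxyphenyl)-4H-chromen-4-one) | O=c1cc(-c2ccc(O)cc2)oc2cc(O)cc(O)c12 | starting material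
15 | 5,7-bis(benzyloxy)-2-(4-benzyloxyphenyl)-4H-chromen-4-one | O=c1cc(-c2ccc(OCc3ccccc3)cc2)oc2cc(OCc3ccccc3)cc(OCc3ccccc3)c12 | intermediate
16 | 5,7-bis(benzyloxy)-2-(4-benzyloxyphenyl)-3-lithio-4H-chromen-4-one | O=c1c([Li])c(-c2ccc(OCc3ccccc3)cc2)oc2cc(OCc3ccccc3)cc(OCc3ccccc3)c12 | intermediate
17 | 5,7-bis(benzyloxy)-2-(4-benzyloxyphenyl)-3-iodo-4H-chromen-4-one | O=c1c(I)c(-c2ccc(OCc3ccccc3)cc2)oc2cc(OCc3ccccc3)cc(OCc3ccccc3)c12 | intermediate
18 | (aS)-3-[(2R)-5,7-bis(benzyloxy)-2-(4-benzyloxyphenyl)chroman-8-yl]-5,7-bis(benzyloxy)-2-(4-benzyloxyphenyl)-4H-chromen-4-one | O=c1c(-c2c(OCc3ccccc3)cc(OCc3ccccc3)c3c2O[C@@H](c2ccc(OCc4ccccc4)cc2)CC3)c(-c2ccc(OCc3ccccc3)cc2)oc2cc(OCc3ccccc3)cc(OCc3ccccc3)c12 | intermediate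
19 | (aS)-3-[(2R)-5,7-dihydroxy-2-(4-hydroxyphenyl)chroman-8-yl]-5,7-dihydroxy-2-(4-hydroxyphenyl)-4H-chromen-4-one | O=c1c(-c2c(O)cc(O)c3c2O[C@@H](c2ccc(O)cc2)CC3)c(-c2ccc(O)cc2)oc2cc(O)cc(O)c12 | intermediate
20 | CNP0179743.1 (cis-fused ketal: ketal carbon S, ring-fusion CH S, flavan C2 R) | O=C1c2c(O)cc(O)cc2O[C@@]2(c3ccc(O)cc3)Oc3cc(O)c4c(c3[C@@H]12)O[C@@H](c1ccc(O)cc1)CC4 | target

**Step count.** Total: 12 steps. Longest linear sequence: 9 steps (1, 2, 4, 5, 6, 7, 8, 11, 12, from compound 1).

**Steps most likely to fail**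

Step 12 (proposed new method). The closure may not be downhill and stay at the flavone. It may also run on, by cleavage of the C2–O1 bond of the new chromanone, to the aromatic 3-aroylbenzofuran isomer. A third failure is rotation of the axis of 19 before closure, which would lose the chirality transfer. The fallback sets out from 19, isolated after the hydrogenolysis, and comes back at 20. Alkaline opening of the chromone ring (aqueous KOH, MeOH, the classical flavone cleavage) should give the β-diketone F1. Mild acid should then cyclodehydrate the 7″-OH onto the 4-hydroxybenzoyl carbonyl, the usual 2-(2-hydroxyaryl)-1,3-diketone to 3-acylbenzofuran condensation, giving the 3-aroyl-2-arylbenzofuran F2; any flavone 19 that re-forms is recycled. F2 is then closed from the other side by a buffered 6-endo oxa-Michael addition of the 2′-hydroxychalcone to flavanone type (NaOAc, EtOH). This should give 20 together with its ketal epimer F3. These are diastereomers and would be separated by preparative HPLC, and F3 is returned to F2 with base and recycled.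

Step 11. The di-ortho-alkoxy boronate may protodeboronate, transmetalation onto the hindered palladium centre may be slow, and the ligand may not control the axis. The fallback sets out from aryllithium 12 and comes back at 18. Transmetalation with ZnCl2 should give the arylzinc chloride F4, which is coupled with 17 in a Negishi reaction under an achiral catalyst (Pd(OAc)2/SPhos, THF, 50 °C). This gives 18 and its (aR)-atropisomer F5 under substrate control only. The two are separated as diastereomers, and F5 is equilibrated thermally (toluene, reflux) and recycled.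

Step 4. The electron-rich ambident phenoxide may be allylated on carbon, the linear ether may form, and the p-alkoxy-substituted branched ether may re-ionise with loss of enantiopurity; the vinylphenol 3 is also acid- and air-sensitive. The fallback sets out from 2 and comes back at 8. The asymmetric iridium-catalysed etherification is run on the lithium phenoxide of salicylaldehyde 2, which is conjugated to the formyl group and much less carbon-nucleophilic, to give the aldehyde ether F6. The styrene is then introduced by Wittig methylenation (Ph3PCH3Br, KOtBu, THF).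

**Further compounds**

F1 | step 12 | 2-[(2R)-5,7-dihydroxy-2-(4-hydroxyphenyl)chroman-8-yl]-1-(4-hydroxyphenyl)-3-(2,4,6-trihydroxyphenyl)propane-1,3-dione | O=C(c1ccc(O)cc1)C(C(=O)c1c(O)cc(O)cc1O)c1c(O)cc(O)c2c1O[C@@H](c1ccc(O)cc1)CC2
F2 | step 12 | 3-aroyl-2-arylbenzofuran isomer, (2R)-flavan-fused [2-(4-hydroxyphenyl)benzofuran-3-yl](2,4,6-trihydroxyphenyl)methanone | O=C(c1c(O)cc(O)cc1O)c1c(-c2ccc(O)cc2)oc2cc(O)c3c(c12)O[C@@H](c1ccc(O)cc1)CC3
F3 | step 12 | ketal epimer of 20 (ketal carbon R, ring-fusion CH R, flavan C2 R) | O=C1c2c(O)cc(O)cc2O[C@]2(c3ccc(O)cc3)Oc3cc(O)c4c(c3[C@H]12)O[C@@H](c1ccc(O)cc1)CC4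
F4 | step 11 | [(2R)-5,7-bis(benzyloxy)-2-(4-benzyloxyphenyl)chroman-8-yl]zinc chloride | c1(OCc2ccccc2)cc(OCc2ccccc2)c2c(c1[Zn]Cl)O[C@@H](c1ccc(OCc3ccccc3)cc1)CC2
F5 | step 11 | (aR)-atropisomer of 18 (axis not expressible in SMILES) | O=c1c(-c2c(OCc3ccccc3)cc(OCc3ccccc3)c3c2O[C@@H](c2ccc(OCc4ccccc4)cc2)CC3)c(-c2ccc(OCc3ccccc3)cc2)oc2cc(OCc3ccccc3)cc(OCc3ccccc3)c12
F6 | step 4 | (R)-2,4-bis(benzyloxy)-6-{[1-(4-benzyloxyphenyl)allyl]oxy}benzaldehyde | O=Cc1c(OCc2ccccc2)cc(OCc2ccccc2)cc1O[C@@H](c1ccc(OCc2ccccc2)cc1)C=C
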